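**Retrosynthetic overview**
The route rests on the side-chain stereocentre C6', which carries ethyl, hydroxymethyl and the (2'E,4'E)-dienoate and is therefore the α-carbon of butanal. C6'–C7' is made by enamine hydroxymethylation and C4'=C5' by vinylogous Horner–Wadsworth–Emmons olefination with a 4-phosphonocrotonate already esterified to C3–O of ring A.
That phosphonate comes from the C7-silylated core alcohol, whose C3 carbinol is set by hydride reduction of a saturated C3 ketone on the face opposite the angular C5 methyl.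
Ring A is taken from p-benzoquinone monoketal: the C4 methyl enters by Cu-catalysed conjugate addition and the C3 oxygen is carried as the ketal. Ring B is then closed by Robinson annulation with methyl vinyl ketone, which sets the quaternary C5.
The C1=C2 bond (Saegusa–Ito) and the C7/C8 diosphenol (enolate hydroxylation, oxidation) are added last.

Key step: step 14

Numbering: core atoms carry eremophilane numbers. Ring A is C1–C5 and C10 (C3 bears the ester oxygen, C4 and C5 the methyls). Ring B is C5–C10 (C7 enol, C8 ketone). The acyl chain is C1'–C6', with hydroxymethyl carbon C7' and ethyl C8'–C9'.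
Assumption: the (S,R,R)-phosphoramidite is taken to deliver the 5R adduct 2, by analogy with its facial sense on cyclohex-2-enone (here the ketal carbon outranks the α-carbon, so the same face gives R). If the first run shows the opposite sense, the (R,S,S)-ligand is used and nothing else changes.

**Step 1**
Reactants: 1 4,4-dimethoxycyclohexa-2,5-dien-1-one
Product: 2 (5R)-4,4-dimethoxy-5-methylcyclohex-2-en-1-one
Conditions: Me2Zn (1.2 equiv), Cu(OTf)2 (2 mol%), (S,R,R)-phosphoramidite from (S)-BINOL and bis[(R)-1-phenylethyl]amine (4 mol%), toluene, −25 °C; aq. NH4Cl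
Reagents that add atoms: dimethylzinc, C[Zn]C
Why: Copper/phosphoramidite-catalysed enantioselective conjugate addition of a dialkylzinc desymmetrises the quinone monoketal; the ligand-bound copper delivers methyl to one β-carbon and sets the future C4 as R, and the zinc enolate should resist a second addition until quench.

**Step 2**
Reactants: 2 (5R)-4,4-dimethoxy-5-methylcyclohex-2-en-1-one
Product: 3 (5R)-4,4-dimethoxy-5,6-dimethylcyclohex-2-en-1-one (C6 epimers)
Conditions: LiN(iPr)2, THF, −78 °C; MeI, DMPU, −78 → −20 °C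
Reagents that add atoms: iodomethane, CI
Why: Kinetic α'-enolate alkylation, C6 being the only enolisable position because C4 is quaternary; the C6 configuration is immaterial since this carbon is enolised again in step 4.

**Step 3**
Reactants: 3 (5R)-4,4-dimethoxy-5,6-dimethylcyclohex-2-en-1-one
Product: 4 (3R)-4,4-dimethoxy-2,3-dimethylcyclohexan-1-one (C2 epimers)
Conditions: H2 (1 atm), 5% Pd/C, EtOAc, Et3N (trace), rt
Reagents that add atoms: none
Why: Heterogeneous hydrogenation of the enone C=C leaves ketone and ketal intact (the amine suppresses ionisation of the allylic ketal), and the C3 methyl centre is β to the carbonyl and cannot epimerise.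

**Step 4**
Reactants: 4 (3R)-4,4-dimethoxy-2,3-dimethylcyclohexan-1-one; 5 methyl vinyl ketone
Product: 8 (4aR,5R)-6,6-dimethoxy-4a,5-dimethyl-4,4a,5,6,7,8-hexahydronaphthalen-2(3H)-one, via Michael adduct 6 (not isolated), via ketol 7 (not isolated)
Conditions: NaOMe (0.2 equiv), MeOH, 5 added slowly, −10 °C → rt; then NaOMe (1 equiv), 60 °C
Reagents that add atoms: none
Why: Robinson annulation, in which the more substituted enolate adds to the enone on the face opposite the neighbouring methyl, so the new quaternary carbon (target C5) should carry its methyl cis to the C4 methyl, and a 6-(enolendo)-exo-trig aldol condensation then closes ring B; minor regio- and stereoisomers are expected to be removable by chromatography.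

**Step 5**
Reactants: 8 (4aR,5R)-6,6-dimethoxy-4a,5-dimethyl-4,4a,5,6,7,8-hexahydronaphthalen-2(3H)-one
Product: 9 (4aR,5R)-4a,5-dimethyl-4,4a,7,8-tetrahydronaphthalene-2,6(3H,5H)-dione
Conditions: PPTS (cat.), acetone/H2O, rt
Reagents that add atoms: water, O
Why: Mild acid-catalysed hydrolysis of the dimethyl ketal through the oxocarbenium ion; the weak acid should not enolise the new C3 ketone toward the C4 methyl centre.

**Step 6**
Reactants: 9 (4aR,5R)-4a,5-dimethyl-4,4a,7,8-tetrahydronaphthalene-2,6(3H,5H)-dione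
Product: 10 (4aR,5R,6S)-6-hydroxy-4a,5-dimethyl-4,4a,5,6,7,8-hexahydronaphthalen-2(3H)-one
Conditions: LiBH(s-Bu)3 (1.05 equiv), THF, −78 °C; aq. NH4Cl
Reagents that add atoms: none
Why: Bulky trialkylborohydride reduction, in which the saturated C3 ketone should react much faster than the β,β-disubstituted enone, and equatorial attack from the face opposite the axial angular C5 methyl gives the axial C3 alcohol cis to both methyls (3S).

**Step 7**
Reactants: 10 (4aR,5R,6S)-6-hydroxy-4a,5-dimethyl-4,4a,5,6,7,8-hexahydronaphthalen-2(3H)-one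
Product: 12 (4aR,5R,6S)-4a,5-dimethyl-6-(triethylsilyloxy)-4,4a,5,6-tetrahydronaphthalen-2(3H)-one, via bis-silyl dienol ether 11 (not isolated)
Conditions: Et3SiOTf (2.5 equiv), Et3N, CH2Cl2, 0 °C → rt; then Pd(OAc)2 (1.1 equiv), MeCN, rt
Reagents that add atoms: triethylsilyl trifluoromethanesulfonate, CC[Si](CC)(CC)OS(=O)(=O)C(F)(F)F
Why: The silyl triflate/amine pair silylates the C3 hydroxyl and soft-enolises the enone to the extended C8(O)=C9–C10=C1 dienol silyl ether, and Saegusa–Ito oxidation with divalent palladium (palladation at C1, β-hydride elimination from C2) should give the linear C9=C10/C1=C2 dienone.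

**Step 8**
Reactants: 12 (4aR,5R,6S)-4a,5-dimethyl-6-(triethylsilyloxy)-4,4a,5,6-tetrahydronaphthalen-2(3H)-one
Product: 13 (4aR,5R,6S)-3-hydroxy-4a,5-dimethyl-6-(triethylsilyloxy)-4,4a,5,6-tetrahydronaphthalen-2(3H)-one (C3 epimers)
Conditions: KN(SiMe3)2, THF, −78 °C; 2-(phenylsulfonyl)-3-phenyloxaziridine, −78 °C; aq. NH4Cl
Reagents that add atoms: 2-(phenylsulfonyl)-3-phenyloxaziridine, O=S(=O)(c1ccccc1)N1OC1c1ccccc1
Why: Enolate hydroxylation, in which the hindered amide removes the α'-methylene proton at target C7 kinetically (cross-conjugated enolate) rather than the remote C3–H and the oxaziridine transfers electrophilic oxygen; the new carbinol centre is destroyed in step 9.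

**Step 9**
Reactants: 13 (4aR,5R,6S)-3-hydroxy-4a,5-dimethyl-6-(triethylsilyloxy)-4,4a,5,6-tetrahydronaphthalen-2(3H)-one
Product: 14 (4aS,5R,6S)-3-hydroxy-4a,5-dimethyl-6-(triethylsilyloxy)-5,6-dihydronaphthalen-2(4aH)-one
Conditions: Dess–Martin periodinane, NaHCO3, CH2Cl2, 0 °C → rt
Reagents that add atoms: none
Why: Dess–Martin oxidation of the acyloin gives the C7,C8-dione, which should tautomerise toward C6 (the only side with an α-hydrogen) to the cross-conjugated diosphenol.

**Step 10**
Reactants: 14 (4aS,5R,6S)-3-hydroxy-4a,5-dimethyl-6-(triethylsilyloxy)-5,6-dihydronaphthalen-2(4aH)-one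
Product: 15 (4aS,5R,6S)-3-(tert-butyldimethylsilyloxy)-4a,5-dimethyl-6-(triethylsilyloxy)-5,6-dihydronaphthalen-2(4aH)-one
Conditions: TBSCl, imidazole, DMF, 0 °C → rt
Reagents that add atoms: tert-butyldimethylsilyl chloride, CC(C)(C)[Si](C)(C)Cl
Why: O-silylation of the acidic enol hydroxyl by the imidazole-activated silyl chloride caps C7–OH against the acylating agent and the base used later.

**Step 11**
Reactants: 15 (4aS,5R,6S)-3-(tert-butyldimethylsilyloxy)-4a,5-dimethyl-6-(triethylsilyloxy)-5,6-dihydronaphthalen-2(4aH)-one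
Product: 16 (4aS,5R,6S)-3-(tert-butyldimethylsilyloxy)-6-hydroxy-4a,5-dimethyl-5,6-dihydronaphthalen-2(4aH)-one
Conditions: PPTS, MeOH/CH2Cl2, 0 °C → rt
Reagents that add atoms: none
Why: Acid-catalysed methanolysis cleaves the alkyl triethylsilyl ether, whereas the tert-butyldimethylsilyl ether of the electron-poor diosphenol behaves like an aryl silyl ether and should survive.

**Step 12**
Reactants: 17 triethyl 4-phosphonocrotonate
Product: 18 (2E)-4-(diethoxyphosphoryl)but-2-enoic acid
Conditions: LiOH·H2O (1.1 equiv), THF/H2O, 0 °C → rt; then 1 M HCl to pH 2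
Reagents that add atoms: lithium hydroxide, [Li+].[OH-]
Why: Saponification of the carboxylic ethyl ester by acyl substitution; the diethyl phosphonate is not cleaved under these mild conditions.

**Step 13**
Reactants: 16 (4aS,5R,6S)-3-(tert-butyldimethylsilyloxy)-6-hydroxy-4a,5-dimethyl-5,6-dihydronaphthalen-2(4aH)-one; 18 (2E)-4-(diethoxyphosphoryl)but-2-enoic acid
Product: 19 (1R,2S,8aS)-7-(tert-butyldimethylsilyloxy)-1,8a-dimethyl-6-oxo-1,2,6,8a-tetrahydronaphthalen-2-yl (2E)-4-(diethoxyphosphoryl)but-2-enoate
Conditions: EDC·HCl, DMAP, CH2Cl2, 0 °C → rt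
Reagents that add atoms: none
Why: Steglich esterification through the acylpyridinium ion acylates the C3 hydroxyl without touching the C3–O bond, so the configuration is retained; any double-bond shift to the β,γ-isomer would be harmless because both isomers give the same anion in step 14.

**Step 14**
Reactants: 19 (1R,2S,8aS)-7-(tert-butyldimethylsilyloxy)-1,8a-dimethyl-6-oxo-1,2,6,8a-tetrahydronaphthalen-2-yl (2E)-4-(diethoxyphosphoryl)but-2-enoate; 20 butanal; 21 formaldehyde
Product: 23 (1R,2S,8aS)-7-(tert-butyldimethylsilyloxy)-1,8a-dimethyl-6-oxo-1,2,6,8a-tetrahydronaphthalen-2-yl (2E,4E,6R)-6-(hydroxymethyl)octa-2,4-dienoate, via hydroxy aldehyde 22 (not isolated)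
Conditions: 20 (3 equiv), 21 (37% aq., 4.5 equiv), (R)-α,α-diphenylprolinol trimethylsilyl ether (0.3 equiv), pH 7 phosphate buffer, toluene, 0 °C → rt; toluene phase washed (brine), dried (Na2SO4), added to 19 (1 equiv) + LiN(SiMe3)2 (0.95 equiv), THF, −78 → 0 °C
Reagents that add atoms: none
Why: The (R)-prolinol silyl ether condenses with butanal to the (E)-anti enamine whose CPh2OSiMe3 group covers one face, so formaldehyde is attacked from the open Re face of the α-carbon and hydrolysis releases (S)-2-(hydroxymethyl)butanal 22, whose stereocentre becomes C6' (R, only the CIP ranking changes) once the formyl carbon is olefinated. The closest known reaction type is the enamine-catalysed α-hydroxymethylation of aldehydes with aqueous formaldehyde followed by in situ Wittig-type olefination, run here as a vinylogous Horner–Wadsworth–Emmons reaction. The lithium anion of 19 adds through its phosphorus-bearing γ-carbon to the aldehyde, and syn-elimination of diethyl phosphate from the equilibrated adduct should give the 4'E alkene while the 2'E bond is kept. No ring is closed. The step needs chemoselectivity for 22 over the trienone and over residual formaldehyde; this is secured by washing formaldehyde out of the toluene phase, by using 22 in excess and by the low basicity of the stabilised anion at −78 °C, which should also keep the α-stereocentre of 22 from enolising. The three core stereocentres are spectators and the C7 enol stays capped as its silyl ether.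

**Step 15**
Reactants: 23 (1R,2S,8aS)-7-(tert-butyldimethylsilyloxy)-1,8a-dimethyl-6-oxo-1,2,6,8a-tetrahydronaphthalen-2-yl (2E,4E,6R)-6-(hydroxymethyl)octa-2,4-dienoate
Product: 24 Septeremophilane E
Conditions: HF·pyridine, pyridine, THF, 0 °C
Reagents that add atoms: none
Why: Fluoride-driven cleavage of the enol silyl ether (Si–F bond formation) under pyridine buffering should spare the dienoate, the allylic ester linkage and the C6' stereocentre.

**Compound list**
1 | 4,4-dimethoxycyclohexa-2,5-dien-1-one | COC1(OC)C=CC(=O)C=C1 | starting material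
2 | (5R)-4,4-dimethoxy-5-methylcyclohex-2-en-1-one | COC1(OC)C=CC(=O)C[C@H]1C | intermediate
3 | (5R)-4,4-dimethoxy-5,6-dimethylcyclohex-2-en-1-one (C6 epimers) | COC1(OC)C=CC(=O)C(C)[C@H]1C | intermediate
4 | (3R)-4,4-dimethoxy-2,3-dimethylcyclohexan-1-one (C2 epimers) | COC1(OC)CCC(=O)C(C)[C@H]1C | intermediate
5 | methyl vinyl ketone | CC(=O)C=C | starting material
6 | (2R,3R)-4,4-dimethoxy-2,3-dimethyl-2-(3-oxobutyl)cyclohexan-1-one (Michael adduct) | COC1(OC)CCC(=O)[C@](C)(CCC(C)=O)[C@H]1C | intermediate
7 | (4aR,5R)-8a-hydroxy-6,6-dimethoxy-4a,5-dimethyloctahydronaphthalen-2(1H)-one (ketol, 8a epimers) | COC1(OC)CCC2(O)CC(=O)CC[C@]2(C)[C@H]1C | intermediate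
8 | (4aR,5R)-6,6-dimethoxy-4a,5-dimethyl-4,4a,5,6,7,8-hexahydronaphthalen-2(3H)-one | COC1(OC)CCC2=CC(=O)CC[C@]2(C)[C@H]1C | intermediate
9 | (4aR,5R)-4a,5-dimethyl-4,4a,7,8-tetrahydronaphthalene-2,6(3H,5H)-dione | O=C1CCC2=CC(=O)CC[C@]2(C)[C@H]1C | intermediate
10 | (4aR,5R,6S)-6-hydroxy-4a,5-dimethyl-4,4a,5,6,7,8-hexahydronaphthalen-2(3H)-one | O[C@H]1CCC2=CC(=O)CC[C@]2(C)[C@H]1C | intermediate
11 | (4aR,5R,6S)-4a,5-dimethyl-2,6-bis(triethylsilyloxy)-3,4,4a,5,6,7-hexahydronaphthalene (bis-silyl dienol ether) | CC[Si](CC)(CC)O[C@H]1CC=C2C=C(O[Si](CC)(CC)CC)CC[C@]2(C)[C@H]1C | intermediate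
12 | (4aR,5R,6S)-4a,5-dimethyl-6-(triethylsilyloxy)-4,4a,5,6-tetrahydronaphthalen-2(3H)-one | CC[Si](CC)(CC)O[C@H]1C=CC2=CC(=O)CC[C@]2(C)[C@H]1C | intermediate
13 | (4aR,5R,6S)-3-hydroxy-4a,5-dimethyl-6-(triethylsilyloxy)-4,4a,5,6-tetrahydronaphthalen-2(3H)-one (C3 epimers) | CC[Si](CC)(CC)O[C@H]1C=CC2=CC(=O)C(O)C[C@]2(C)[C@H]1C | intermediate
14 | (4aS,5R,6S)-3-hydroxy-4a,5-dimethyl-6-(triethylsilyloxy)-5,6-dihydronaphthalen-2(4aH)-one | CC[Si](CC)(CC)O[C@H]1C=CC2=CC(=O)C(O)=C[C@]2(C)[C@H]1C | intermediate
15 | (4aS,5R,6S)-3-(tert-butyldimethylsilyloxy)-4a,5-dimethyl-6-(triethylsilyloxy)-5,6-dihydronaphthalen-2(4aH)-one | CC[Si](CC)(CC)O[C@H]1C=CC2=CC(=O)C(O[Si](C)(C)C(C)(C)C)=C[C@]2(C)[C@H]1C | intermediate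
16 | (4aS,5R,6S)-3-(tert-butyldimethylsilyloxy)-6-hydroxy-4a,5-dimethyl-5,6-dihydronaphthalen-2(4aH)-one (core alcohol) | O[C@H]1C=CC2=CC(=O)C(O[Si](C)(C)C(C)(C)C)=C[C@]2(C)[C@H]1C | intermediate
17 | triethyl 4-phosphonocrotonate | CCOC(=O)/C=C/CP(=O)(OCC)OCC | starting material
18 | (2E)-4-(diethoxyphosphoryl)but-2-enoic acid | CCOP(=O)(OCC)C/C=C/C(=O)O | intermediate
19 | (1R,2S,8aS)-7-(tert-butyldimethylsilyloxy)-1,8a-dimethyl-6-oxo-1,2,6,8a-tetrahydronaphthalen-2-yl (2E)-4-(diethoxyphosphoryl)but-2-enoate | CCOP(=O)(OCC)C/C=C/C(=O)O[C@H]1C=CC2=CC(=O)C(O[Si](C)(C)C(C)(C)C)=C[C@]2(C)[C@H]1C | intermediate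
20 | butanal | CCCC=O | starting material
21 | formaldehyde | C=O | starting material
22 | (S)-2-(hydroxymethyl)butanal | CC[C@H](C=O)CO | intermediate
23 | (1R,2S,8aS)-7-(tert-butyldimethylsilyloxy)-1,8a-dimethyl-6-oxo-1,2,6,8a-tetrahydronaphthalen-2-yl (2E,4E,6R)-6-(hydroxymethyl)octa-2,4-dienoate | CC[C@H](/C=C/C=C/C(=O)O[C@H]1C=CC2=CC(=O)C(O[Si](C)(C)C(C)(C)C)=C[C@]2(C)[C@H]1C)CO | intermediate
24 | Septeremophilane E | CC[C@H](/C=C/C=C/C(=O)O[C@H]1C=CC2=CC(=O)C(O)=C[C@]2(C)[C@H]1C)CO | target

Total step count: 15. Longest linear sequence: 14 steps (steps 1–11 and 13–15; step 12 is a one-step side branch).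

**Steps most likely to fail**

Step 14: water and free formaldehyde carried over from the organocatalytic stage may protonate or methylenate the phosphonate anion, and the unprotected β-hydroxy aldehyde may racemise or lose water in the basic medium before it is olefinated. The fallback sets out from 19 and returns at 24. Compound 22 is generated as in step 14 but silylated in the same flask (TBSCl, imidazole) and purified as (S)-2-[(tert-butyldimethylsilyloxy)methyl]butanal F1. A conventional two-component Horner–Wadsworth–Emmons reaction of dry F1 with the LiN(SiMe3)2-derived anion of 19 (THF, −78 → 0 °C) should give the bis-silyl ether (1R,2S,8aS)-7-(tert-butyldimethylsilyloxy)-1,8a-dimethyl-6-oxo-1,2,6,8a-tetrahydronaphthalen-2-yl (2E,4E,6R)-6-[(tert-butyldimethylsilyloxy)methyl]octa-2,4-dienoate F2. Buffered HF·pyridine then removes both silyl groups to give 24.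

Step 4: enolisation and Michael addition may occur at the unsubstituted α-methylene or on the face syn to the neighbouring methyl, and methyl vinyl ketone may polymerise under the alkoxide conditions. The fallback sets out from 4 and returns at 8. Thermodynamic silylation (Me3SiCl, Et3N, NaI, MeCN) should give the more substituted enol ether {[(3R)-4,4-dimethoxy-2,3-dimethylcyclohex-1-en-1-yl]oxy}trimethylsilane F3. MeLi releases the regiodefined lithium enolate, which is trapped at −78 °C with 3-(trimethylsilyl)but-3-en-2-one to give (2R,3R)-4,4-dimethoxy-2,3-dimethyl-2-[3-oxo-2-(trimethylsilyl)butyl]cyclohexan-1-one F4. KOH in MeOH then removes the silyl group and effects the aldol condensation to 8.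

Step 7: palladation of the dienol ether at C9 followed by protonolysis may simply return the enone, or the dienol ether may hydrolyse before it is oxidised. The fallback sets out from 11 and returns at 12. N-bromosuccinimide (THF, 0 °C) should brominate the dienol ether at its γ-carbon to give (4aR,5R,6S)-8-bromo-4a,5-dimethyl-6-(triethylsilyloxy)-4,4a,5,6,7,8-hexahydronaphthalen-2(3H)-one F5. Dehydrobromination with LiBr/Li2CO3 in DMF at 100 °C then gives the linear dienone 12.

Further compounds
F1 | step 14 | (S)-2-[(tert-butyldimethylsilyloxy)methyl]butanal | CC[C@H](C=O)CO[Si](C)(C)C(C)(C)C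
F2 | step 14 | (1R,2S,8aS)-7-(tert-butyldimethylsilyloxy)-1,8a-dimethyl-6-oxo-1,2,6,8a-tetrahydronaphthalen-2-yl (2E,4E,6R)-6-[(tert-butyldimethylsilyloxy)methyl]octa-2,4-dienoate | CC[C@H](/C=C/C=C/C(=O)O[C@H]1C=CC2=CC(=O)C(O[Si](C)(C)C(C)(C)C)=C[C@]2(C)[C@H]1C)CO[Si](C)(C)C(C)(C)C
F3 | step 4 | {[(3R)-4,4-dimethoxy-2,3-dimethylcyclohex-1-en-1-yl]oxy}trimethylsilane | COC1(OC)CCC(O[Si](C)(C)C)=C(C)[C@H]1C
F4 | step 4 | (2R,3R)-4,4-dimethoxy-2,3-dimethyl-2-[3-oxo-2-(trimethylsilyl)butyl]cyclohexan-1-one | COC1(OC)CCC(=O)[C@](C)(CC([Si](C)(C)C)C(C)=O)[C@H]1C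
F5 | step 7 | (4aR,5R,6S)-8-bromo-4a,5-dimethyl-6-(triethylsilyloxy)-4,4a,5,6,7,8-hexahydronaphthalen-2(3H)-one (C8 epimers) | CC[Si](CC)(CC)O[C@H]1CC(Br)C2=CC(=O)CC[C@]2(C)[C@H]1C
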